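Readings and results stem from a simulated flask with made-up constants; the scatter is artificial.

If Z and E are made side by side, neither feeds the other and their two rates keep one proportion as the charges fall, then their ratio stays put through a run, and late readings can speak for the early minutes.

| flask | X | G | remark | time |
|---|---|---|---|---|
| south-west | 17 mM | 13.2 mM | run made earlier |  |
| west | 26 mM | 13.2 mM | run made earlier |  |
| north-east | 12 mM | 20 mM | run made earlier |  |
| flask | 12 mM | 13.2 mM |  | 15 d |

| run | time / d | Z / % | E / % | X / % |
|---|---|---|---|---|
| south-west | 5.00 | 1 | 74 | 4 |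
| south-west | 10.0 | 0 | 78 | 4 |
| south-west | 15.0 | 2 | 76 | 5 |
| south-west | 20.0 | 3 | 75 | 2 |
| west | 2.50 | 0 | 53 | 16 |
| west | 6.00 | 0 | 47 | 6 |
| west | 12.0 | 1 | 51 | 4 |
| west | 20.0 | 0 | 50 | 3 |
| north-east | 5.00 | 1 | 98 | 0 |
| north-east | 10.0 | 2 | 97 | 0 |
| north-east | 15.0 | 2 | 98 | 0 |
| north-east | 20.0 | 2 | 99 | 0 |

(readings scatter by 1.5 percentage points)

1. ratio of Z to E at 5.0 min
2. ratio of Z to E at 15 d

- what was read earlier has a scatter of 1.5 percentage points, one standard deviation

No run was read before 2.50 d, so the early end of this flask has to be joined to the late end by that rule. The north-east run tests one part of it, the draining. With X read at 0% from 5.00 d to 20.0 d, Z draining into E would show as a fall, yet Z moves by 1 percentage point over those readings, less than the scatter of 1.5 points. Summed over that run, Z over E reads 0.0179. This is the split, the Z made per E made, a selectivity factor, and it is a reading that rests on Z values of 1% to 2%.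

The flask, like the north-east run, holds more G than X, at 1.10 equivalents. The reckoning here therefore commits to the split at both times, 0.0179 at 5.0 min and at 15 d. The forecast agrees at 15 d with 0.018, but differs at 5.0 min with 0.05, on the ground that “If Z is a kinetic product that later drains to E, it could be much higher”.

The flask gives 0.0170 at 5.0 min and 0.0170 at 15 d, and its Z stands at 1.61% at 0.450 d and at 1.64% at 15.0 d.

    X ⇌ Q, settled at all times (K = 0.610)
    X + G → Z (k = 3.00 M⁻¹ h⁻¹)
    G + Q → E (k = 290 M⁻¹ h⁻¹)
    2 Q → J (k = 7.20 M⁻¹ h⁻¹)

In this flask the split times the 97.0% of E gives 1.74% of Z, and the flask holds 1.64%. The neighbouring flask, charged with 20 mM of X, has 0.660 equiv of G and ends with 0% of its G left. Its 64.9% of E times the split gives 1.16% of Z, and that flask holds 1.10%.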